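**Retrosynthetic overview**

1. Ring B (the tetrahydrofuran whose ArCH–O carbon is bonded to the C–OH ring-fusion carbon) is cut last, at its ArCH–O bond, by cationic cyclodehydration of a triol. Its aryl group comes from an aryllithium and a lactone carbonyl, and the tertiary OH from hydroxylation of the lactone enolate at the ring-fusion carbon.
2. Ring A (ArCH–O–CH2–C) of the resulting cis-fused bicyclic lactone is cut at both its ArCH–O bond and its CH2–C(ring fusion) bond: a formal [3+2] cycloaddition of formaldehyde to an aryl cyclopropane lactone.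
3. Enabling feature: in ring A the O–CH2 unit is one formaldehyde molecule lying between a benzylic carbon with a cation-stabilising 3,4-dimethoxyphenyl group and the ring-fusion carbon, which is alpha to the benzylic carbon of ring B (carried as a lactone carbonyl). This 1,3 donor/acceptor pair can be stored as one cyclopropane bond.
4. The endo-aryl cyclopropane lactone comes from a (Z)-cinnamyl diazoacetate by enantioselective intramolecular cyclopropanation, the only catalyst-controlled stereo-event. The ring-fusion CH set there relays the other three stereocentres.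
5. Ring order: cyclopropane plus lactone (ring B at the carbonyl level) together, then ring A in the key step, then ring B re-formed as the cyclic ether.

Key step: step 5

Remark: Rh2(5R-MEPY)4 is taken to show the sense of induction usual for its catalyst family with (Z)-allylic diazoacetates (the 5S catalyst would give the mirror-image series), and the keto diol of step 7 is written in its open form although it may rest as the cyclic hemiketal.

**Route**

Step 1
Reactants: 1 4-iodo-1,2-dimethoxybenzene; 2 prop-2-yn-1-ol
Product: 3 3-(3,4-dimethoxyphenyl)prop-2-yn-1-ol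
Conditions: Pd(PPh3)2Cl2 (2 mol%), CuI (4 mol%), Et3N, THF, rt
Reagents that add atoms: none
Why: Sonogashira coupling of an aryl iodide with a terminal alkyne is reliable at room temperature and tolerates the free alcohol.

Step 2
Reactants: 3 3-(3,4-dimethoxyphenyl)prop-2-yn-1-ol
Product: 4 (2Z)-3-(3,4-dimethoxyphenyl)prop-2-en-1-ol
Conditions: H2 (1 atm), Pd/CaCO3–Pb(OAc)2 (Lindlar catalyst), quinoline, EtOAc, rt, stopped after one equivalent of H2
Reagents that add atoms: none
Why: Lindlar semi-hydrogenation adds H2 syn on the poisoned palladium surface and should give the (Z)-alkene, which is needed to place the aryl group cis (endo) on the later cyclopropane.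

Step 3
Reactants: 4 (2Z)-3-(3,4-dimethoxyphenyl)prop-2-en-1-ol
Product: 6 (2Z)-3-(3,4-dimethoxyphenyl)prop-2-en-1-yl diazoacetate, via glyoxylate tosylhydrazone ester 5 (not isolated)
Conditions: TsNHN=CHCOCl (1.8 equiv), PhNMe2, CH2Cl2, 0 °C; then Et3N, 0 °C to rt
Reagents that add atoms: glyoxylic acid chloride 4-methylbenzenesulfonylhydrazone, Cc1ccc(cc1)S(=O)(=O)NN=CC(Cl)=O
Why: Acylation of the alcohol by the acid chloride, then base-induced loss of sulfinate from the tosylhydrazone (Bamford–Stevens-type diazo formation), is a standard one-flask route to allylic diazoacetates and leaves the (Z)-alkene untouched.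

Step 4
Reactants: 6 (2Z)-3-(3,4-dimethoxyphenyl)prop-2-en-1-yl diazoacetate
Product: 7 (1S,5R,6S)-6-(3,4-dimethoxyphenyl)-3-oxabicyclo[3.1.0]hexan-2-one (aryl endo)
Conditions: Rh2(5R-MEPY)4 (1 mol%), CH2Cl2, reflux, slow addition of 6
Reagents that add atoms: none
Why: Intramolecular cyclopropanation by a chiral dirhodium carboxamidate carbenoid is concerted and stereospecific, so the (Z)-alkene should give the endo-aryl (cis) cyclopropane, and the catalyst selects the alkene face, which sets the CH centre next to the CH2O carbon that persists into the target as the ring-fusion CH.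

Step 5
Reactants: 7 (1S,5R,6S)-6-(3,4-dimethoxyphenyl)-3-oxabicyclo[3.1.0]hexan-2-one
Product: 9 (3aR,4S,6aR)-4-(3,4-dimethoxyphenyl)tetrahydro-1H,3H-furo[3,4-c]furan-1-one, via oxocarbenium enolate zwitterion 8 (not isolated)
Conditions: (CH2O)n (5 equiv), Sc(OTf)3 (20 mol%), 4 Å MS, CH2Cl2, 0 °C to rt
Reagents that add atoms: formaldehyde (supplied as paraformaldehyde), C=O
Why: Proposed new method: Sc(OTf)3 on the lactone carbonyl (acceptor on the future ring-fusion carbon) and the 3,4-dimethoxyphenyl donor on the benzylic carbon polarise the cyclopropane bond between these two carbons, so that formaldehyde oxygen opens it at the benzylic carbon to give the oxocarbenium enolate 8, whose enolate carbon then attacks the O=CH2 carbon (an aldol-first sequence ending in O-capture of the benzylic cation leads to the same product); the closest known reaction type is the Lewis acid-catalysed formal [3+2] cycloaddition of aldehydes with 2-arylcyclopropane-1,1-diesters, and the single lactone acceptor used here should be compensated by the very electron-rich aryl donor and the extra strain of the endo-aryl bicycle. Ring A closes by an aldol-type 5-(enolexo)-endo-trig attack of the enolate on the oxocarbenium carbon, the closure usual for this cycloaddition. The benzylic stereocentre is set by backside attack of oxygen with inversion, which turns the endo (cis) aryl group of 7 into the exo aryl group of 9, and a free benzylic cation is expected to close with the aryl group on the convex face as well. The ring-fusion CH next to the carbonyl can only form cis, because the tethered CH2 reaches only the enolate face on the side of the benzylic carbon, and the stereocentre from step 4 is not touched. The step needs cleavage of the donor–acceptor bond and not of the other two cyclopropane bonds, which the aryl and carbonyl substituents secure, and O-capture at the benzylic carbon in preference to Friedel–Crafts attack of formaldehyde or of the cation on the arene, which a triflate Lewis acid without nucleophilic counter-ion at low temperature should favour.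

Step 6
Reactants: 9 (3aR,4S,6aR)-4-(3,4-dimethoxyphenyl)tetrahydro-1H,3H-furo[3,4-c]furan-1-one
Product: 11 (3aR,4S,6aS)-4-(3,4-dimethoxyphenyl)-6a-hydroxytetrahydro-1H,3H-furo[3,4-c]furan-1-one, via potassium enolate 10 (not isolated)
Conditions: KN(SiMe3)2, THF, −78 °C; 2-(phenylsulfonyl)-3-phenyloxaziridine, −78 °C; AcOH
Reagents that add atoms: 2-(phenylsulfonyl)-3-phenyloxaziridine, O=S(=O)(c1ccccc1)N1OC1c1ccccc1
Why: Davis enolate oxidation: the only alpha-proton sits at the ring-fusion carbon, and the planar enolate of the cis-fused bicycle can take oxygen only on its convex face, so the OH should end up cis to the neighbouring ring-fusion H.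

Step 7
Reactants: 11 (3aR,4S,6aS)-4-(3,4-dimethoxyphenyl)-6a-hydroxytetrahydro-1H,3H-furo[3,4-c]furan-1-one; 12 4-bromo-1,2-dimethoxybenzene
Product: 14 (3,4-dimethoxyphenyl)[(3S,4R,5S)-5-(3,4-dimethoxyphenyl)-3-hydroxy-4-(hydroxymethyl)oxolan-3-yl]methanone, via 3,4-dimethoxyphenyllithium 13 (not isolated)
Conditions: 12 (2.3 equiv), n-BuLi (2.2 equiv), THF, −78 °C; then 11, −78 °C; H2O
Reagents that add atoms: none
Why: Addition of an aryllithium to a gamma-lactone at −78 °C should stop at the ketone stage, because the lithium hemiketalate next to the lithium alkoxide of the tertiary OH resists a second addition, and no stereocentre is touched.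

Step 8
Reactants: 14 (3,4-dimethoxyphenyl)[(3S,4R,5S)-5-(3,4-dimethoxyphenyl)-3-hydroxy-4-(hydroxymethyl)oxolan-3-yl]methanone
Product: 15 (3S,4R,5S)-5-(3,4-dimethoxyphenyl)-3-[(3,4-dimethoxyphenyl)(hydroxy)methyl]-4-(hydroxymethyl)oxolan-3-ol (both carbinol epimers)
Conditions: NaBH4, MeOH, 0 °C to rt
Reagents that add atoms: none
Why: Borohydride reduction of the aryl ketone (through the open form of any hemiketal) gives the benzylic alcohol, whose configuration need not be controlled because it is erased in step 9.

Step 9
Reactants: 15 (3S,4R,5S)-5-(3,4-dimethoxyphenyl)-3-[(3,4-dimethoxyphenyl)(hydroxy)methyl]-4-(hydroxymethyl)oxolan-3-ol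
Product: 16 isogmelinol, (1S,3aS,4R,6aR)-1,4-bis(3,4-dimethoxyphenyl)tetrahydro-1H,3H-furo[3,4-c]furan-3a(4H)-ol
Conditions: camphorsulfonic acid (10 mol%), 4 Å MS, CH2Cl2, 0 °C
Reagents that add atoms: none
Why: Acid-catalysed SN1 cyclodehydration: the 3,4-dimethoxybenzylic alcohol ionises and the primary OH closes ring B on the cation with the aryl group on the convex face, cis to the tertiary OH and away from the CH2 of ring A, which is expected to be the thermodynamically preferred arrangement as well.

**Compound list**

1 | 4-iodo-1,2-dimethoxybenzene | COc1ccc(I)cc1OC | starting material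
2 | prop-2-yn-1-ol | C#CCO | starting material
3 | 3-(3,4-dimethoxyphenyl)prop-2-yn-1-ol | COc1ccc(C#CCO)cc1OC | intermediate
4 | (2Z)-3-(3,4-dimethoxyphenyl)prop-2-en-1-ol | COc1ccc(/C=C\CO)cc1OC | intermediate
5 | (2Z)-3-(3,4-dimethoxyphenyl)prop-2-en-1-yl 2-{2-[(4-methylphenyl)sulfonyl]hydrazinylidene}acetate (not isolated) | COc1ccc(/C=C\COC(=O)C=NNS(=O)(=O)c2ccc(C)cc2)cc1OC | intermediate
6 | (2Z)-3-(3,4-dimethoxyphenyl)prop-2-en-1-yl diazoacetate | COc1ccc(/C=C\COC(=O)C=[N+]=[N-])cc1OC | intermediate
7 | (1S,5R,6S)-6-(3,4-dimethoxyphenyl)-3-oxabicyclo[3.1.0]hexan-2-one, aryl endo | O=C1OC[C@@H]2[C@H](c3ccc(OC)c(OC)c3)[C@H]12 | intermediate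
8 | oxocarbenium enolate zwitterion, drawn without scandium (not isolated) | COc1ccc([C@@H]([O+]=C)[C@H]2COC([O-])=C2)cc1OC | intermediate
9 | (3aR,4S,6aR)-4-(3,4-dimethoxyphenyl)tetrahydro-1H,3H-furo[3,4-c]furan-1-one | COc1ccc([C@H]2OC[C@@H]3C(=O)OC[C@H]23)cc1OC | intermediate
10 | potassium enolate of 9 (not isolated) | COc1ccc([C@H]2OCC3=C([O-])OC[C@H]23)cc1OC.[K+] | intermediate
11 | (3aR,4S,6aS)-4-(3,4-dimethoxyphenyl)-6a-hydroxytetrahydro-1H,3H-furo[3,4-c]furan-1-one | COc1ccc([C@H]2OC[C@]3(O)C(=O)OC[C@H]23)cc1OC | intermediate
12 | 4-bromo-1,2-dimethoxybenzene | COc1ccc(Br)cc1OC | starting material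
13 | 3,4-dimethoxyphenyllithium (not isolated) | [Li]c1ccc(OC)c(OC)c1 | intermediate
14 | (3,4-dimethoxyphenyl)[(3S,4R,5S)-5-(3,4-dimethoxyphenyl)-3-hydroxy-4-(hydroxymethyl)oxolan-3-yl]methanone | COc1ccc([C@H]2OC[C@](O)(C(=O)c3ccc(OC)c(OC)c3)[C@@H]2CO)cc1OC | intermediate
15 | (3S,4R,5S)-5-(3,4-dimethoxyphenyl)-3-[(3,4-dimethoxyphenyl)(hydroxy)methyl]-4-(hydroxymethyl)oxolan-3-ol, both carbinol epimers | COc1ccc([C@H]2OC[C@](O)(C(O)c3ccc(OC)c(OC)c3)[C@@H]2CO)cc1OC | intermediate
16 | isogmelinol, (1S,3aS,4R,6aR)-1,4-bis(3,4-dimethoxyphenyl)tetrahydro-1H,3H-furo[3,4-c]furan-3a(4H)-ol | COc1ccc([C@H]2OC[C@]3(O)[C@@H](c4ccc(OC)c(OC)c4)OC[C@H]23)cc1OC | target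

**Step count and risks**

Total step count: 9. Longest linear sequence: 9 steps (from 1 to 16); 12 enters in step 7.

Steps most likely to fail:

1. Step 5 (the proposed method). Formaldehyde may not be captured: the ring-opened ion pair may reclose or lose a proton to an arylidene lactone, the arene may be hydroxymethylated, or stereochemical fidelity at the benzylic carbon may leak. The fallback uses known reactions only, sets out from 7 and returns at 9. Acid-catalysed methanolysis of the cyclopropane (MeOH, Sc(OTf)3 cat.), a known solvolytic opening of aryl donor–acceptor cyclopropanes with inversion at the benzylic carbon, should give the methyl ether (4R)-4-[(S)-(3,4-dimethoxyphenyl)(methoxy)methyl]oxolan-2-one F1. Detrifluoroacetylative Regitz diazo transfer (LiN(SiMe3)2, CF3CO2CH2CF3, THF, −78 °C; then MsN3, Et3N) should give the diazolactone (4R)-3-diazo-4-[(S)-(3,4-dimethoxyphenyl)(methoxy)methyl]oxolan-2-one F2. Rh2(acam)4-catalysed intramolecular 1,5 C–H insertion of the carbenoid into the O–CH3 group then forms the CH2–C(ring fusion) bond and gives 9, cis-fused by necessity; the carboxamidate ligand is chosen to disfavour attack on the arene.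

2. Step 9. The cation closure may show poor facial selectivity at the new benzylic carbon, the other benzylic ether carbon may epimerise by reversible ionisation, or a pinacol-type 1,2-shift next to the tertiary alcohol may intervene. The fallback avoids any benzylic cation, sets out from 14 and returns at 16. Reagent-controlled Noyori-type transfer hydrogenation (RuCl[(S,S)-TsDPEN](p-cymene), HCO2H/Et3N), for which the aryl ketone model predicts the (R)-carbinol, should give the single triol epimer (3S,4R,5S)-5-(3,4-dimethoxyphenyl)-3-[(R)-(3,4-dimethoxyphenyl)(hydroxy)methyl]-4-(hydroxymethyl)oxolan-3-ol F4. Selective sulfonylation of the primary alcohol (TsCl, Et3N, Bu2SnO cat., CH2Cl2, 0 °C) gives the primary 4-methylbenzenesulfonate of F4, F5. KOtBu in THF at 0 °C then closes ring B by Williamson 5-exo-tet attack of the benzylic alkoxide on the CH2OTs carbon, with retention at the benzylic carbon, to give 16.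

3. Step 6. The bridgehead enolate may open ring A by beta-elimination of the ring oxygen, or may add to the sulfonylimine released by the oxidant. The fallback sets out from 9 and returns at 11. LiN(SiMe3)2 is added to 9 in the presence of Me3SiCl (internal quench, THF, −78 °C), so that the enolate is silylated as it forms, to give the trimethylsilyl ketene acetal of 9, F3. Rubottom oxidation with dimethyldioxirane (acetone/CH2Cl2, −78 °C) on the convex face, then dilute citric acid, should give 11.

**Further compounds**

F1 | step 5 | (4R)-4-[(S)-(3,4-dimethoxyphenyl)(methoxy)methyl]oxolan-2-one | COc1ccc([C@@H](OC)[C@H]2COC(=O)C2)cc1OC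
F2 | step 5 | (4R)-3-diazo-4-[(S)-(3,4-dimethoxyphenyl)(methoxy)methyl]oxolan-2-one | COc1ccc([C@@H](OC)[C@H]2COC(=O)C2=[N+]=[N-])cc1OC
F3 | step 6 | trimethylsilyl ketene acetal of 9 (3aR,4S; C=C between the former carbonyl carbon and the ring-fusion carbon) | COc1ccc([C@H]2OCC3=C(O[Si](C)(C)C)OC[C@H]23)cc1OC
F4 | step 9 | (3S,4R,5S)-5-(3,4-dimethoxyphenyl)-3-[(R)-(3,4-dimethoxyphenyl)(hydroxy)methyl]-4-(hydroxymethyl)oxolan-3-ol | COc1ccc([C@H]2OC[C@](O)([C@H](O)c3ccc(OC)c(OC)c3)[C@@H]2CO)cc1OC
F5 | step 9 | primary 4-methylbenzenesulfonate of F4 | COc1ccc([C@H]2OC[C@](O)([C@H](O)c3ccc(OC)c(OC)c3)[C@@H]2COS(=O)(=O)c3ccc(C)cc3)cc1OC
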